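If starting material and partner are charged in equal amounts, each forward step takes one of each, so the two fall in step and the forward rate goes with the square of what is left.

| setting | ash | south-east | east |
|---|---|---|---|
| starting material | 0.34 M | 0.69 M | 0.69 M |
| partner | 0.69 M | 0.690 M | 0.690 M |
| capture agent | 0.069 M | 0.0690 M | 0.0690 M |
| temperature | 25 °C | 25 °C | 40 °C |
| remark | run made earlier |  |  |
| time |  | 12 h | 12 h |

ash run (percent of the starting material charged)

| time / h | open intermediate / % | product / % | starting material / % | trapped intermediate / % |
|---|---|---|---|---|
| 0.333 | 5.6 | 0 | 93.6 | 0.1 |
| 0.667 | 10.9 | 0.7 | 88.0 | 0.1 |
| 1.00 | 14.8 | 2.2 | 82.9 | 0.5 |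
| 1.33 | 17.8 | 2.0 | 78.9 | 0 |
| 1.50 | 19.5 | 3.8 | 76.9 | 0.7 |
| 2.00 | 22.4 | 5.8 | 70.5 | 0.8 |
| 2.50 | 25.1 | 9.0 | 65.8 | 1.4 |

(standard deviation of a reading: 0.3 percentage points)

- the numbers in the tables scatter with a standard deviation of 0.3 percentage points
- steps that have been proposed: starting material + partner <-> open intermediate; open intermediate -> product; open intermediate + capture agent -> trapped intermediate
- the earlier runs do not show what temperature does; that part of a forecast is a guess

* which of these there is most of at the end, counted by the starting material in it, south-east (product / trapped intermediate / starting material / open intermediate)
* which of these there is most of at the end, counted by the starting material in it, east (product / trapped intermediate / starting material / open intermediate)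
* the largest of these amounts at the end, in percent of the starting material charged, south-east
* the largest of these amounts at the end, in percent of the starting material charged, east

In the ash run the partner lost 8.43 % of its charge by 1.00 h, so I freeze it there and read the fall of starting material to 82.9 % as pseudo-first-order. That reading gives what I carry, the meeting time, the reciprocal of the forward rate constant times the equal charge, with the way back ignored: 5.33 h. In a flask with equal charges, and with the way back still ignored, the share of starting material left at a given time is then the meeting time over the meeting time plus that time.

For south-east at 12 h this leaves 30.8 %, so how much of the remainder has reached product? The ash readings at 2.50 h put product over trapped intermediate, the selectivity factor, at 6.43, a reading with the scatter of a small trapped intermediate figure, from a flask charged with the same capture agent concentration. They also give, as a reading, the open intermediate a life of 4.15 h, its time integral over product, which is shorter than the 12 h of south-east. The feed at that moment, the square of that share over the meeting time, times this life puts my estimate of open intermediate at 7.36 %, and my product for south-east comes to 53.5 %, above my figure for starting material.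

For east I guess 3 times faster, a meeting time of 1.78 h. That leaves 12.9 % and, if the selectivity factor stays as read and open intermediate is not counted, gives my estimate of product near 75.4 %.

The forecast also names product for south-east at 45 % and product for east at 72 %, below my figures, and says “temperature is a guess”.

South-east gives product at 48.3 %, and east gives product at 83.2 %.

    starting material + partner ⇌ open intermediate (K = 5.60 L mol⁻¹, k = 7.90 × 10⁻⁵ L mol⁻¹ s⁻¹, Ea = 74.0 kJ mol⁻¹, ΔH = −35.0 kJ mol⁻¹)
    open intermediate → product (k = 6.00 × 10⁻⁵ s⁻¹, Ea = 95.0 kJ mol⁻¹)
    open intermediate + capture agent → trapped intermediate (k = 9.30 × 10⁻⁵ L mol⁻¹ s⁻¹, Ea = 65.0 kJ mol⁻¹)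
    (constants at 25 °C)

South-east keeps 34.7 % starting material against my 30.8 %. East keeps 12.1 % at 12.0 h, which by the same share makes its meeting time 1.66 h. Carried to 50 h, that meeting time leaves 3.21 %, and east read then holds 3.13 % starting material.

The data are simulated on assumed constants; scatter was added.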